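The rate constants are invented; the flask was simulated.

Flasks zeta and beta take the same charge of Q and differ in the time of reading.

- zeta: Q 0.050 M; time 80 s
- beta: Q 0.050 M; time 120 s

    Q → J (k1 = 0.269 s⁻¹)
    Q + Q ⇌ Q2 (K2 = 43.8 M⁻¹, k2 = 31.2 M⁻¹ s⁻¹)
    X ⇌ J, rate k3*(cs3 - [J]) while solid is left; crystals form when [J] > cs3 (cs3 = 20 mM, k3 = 0.208 s⁻¹)
    J → L (k4 = 0.0137 s⁻¹)

- percentages count the Q that a species holds: one Q2 counts as two
- J is meant together with its X
- for a step with 2 of a species take k times the square, and two of it per event
- solid, in amounts per volume of the solution: X
- run time (zeta): 80 s

- which of the two there is more of at the end, zeta (L / J)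
- which of the two there is more of at the end, beta (L / J)
- amount of J at the end, in percent of the Q charged, zeta
- amount of J at the end, in percent of the Q charged, beta

Q pairs up faster than it closes to J, so we take the dimer, the resting state of Q, as in balance with free Q. That leaves 18.9 mM of Q free, and J climbs at about 5.07 mM s⁻¹. Dissolved J reaches its solubility of 20 mM after about 3.94 s, and crystals begin: the first knee. Crystals answer a shortfall faster than L draws on the solution, so when the feed from Q has faded, dissolved J rests on the level where dissolving matches that loss, 18.8 mM.

The area of dissolved J above solubility equals the crystals standing divided by the dissolving coefficient. Neglecting the first seconds, L made so far is therefore its rate constant times the sum of solubility times time and that quotient. Crystals are the charge less the level less L, so L runs straight with slope 0.257 mM s⁻¹ from a head start of 1.93 mM. With crystals at nil, the same rule gives the quantity we carry: the life of the crystals, the charge less the level, divided by L's rate constant times solubility, 114 s.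

L passes J with its crystals at 89.7 s, when L holds half the charge, later than zeta's reading and earlier than beta's. So we commit to J ahead in zeta, at 55.0%. Beta is read beyond the life, so there dissolved J has been falling from its level by the fourth step, and we commit to L ahead with J at 34.6%.

The forecast, holding that “the excess J crystallises”, gave J ahead at 56% in zeta, and L ahead with J at 36% in beta. The flasks give J 56.0% against L 44.0% in zeta, and J 35.5% against L 64.5% in beta.

X stands at 18.5% in zeta, read before the life of 114 s, and at 0% in beta, read after it. The flask like beta but charged with 0.085 M of Q has a life of 242 s, longer than its reading time. By the same reckoning its L stays on a straight line of the same slope, with a larger head start, and we reckon L at 41.1% of that charge. That flask gives L 40.7% and J 59.3%, of which X holds 37.2%.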